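**Plan**
- Retrosynthetic cuts, in order: the benzyl and benzylidene C–O bonds; O1(l)–C2(l); the C3(l)–O and C4(l)–O bonds (cis-diol from a Z-alkene); C4(l)–C4a(l); O1(u)–C2(u); C2(u)–aryl; then O1(u)–C8a(u), traced back to the C1–C7a bond of a 3-arylindan-1-one; last the arene–C3 bond of that indanone and the chalcone C=C.
- Enabling feature: the upper pyran ring O1(u)–C2(u)–C3(u)–C4(u)–C4a(u)–C8a(u) is the five-membered ring of a 3-arylindane (C2(u), C3(u), C4(u), C4a(u), C8a(u)) with one oxygen inserted between C8a(u) and C2(u), and C4(u) is a benzylic, non-enolisable carbon on ring A.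
- Forward order of rings: benzo-fused five-membered carbocycle (intramolecular Heck), six-membered lactone (Baeyer–Villiger oxygen insertion), upper pyran (Mitsunobu closure after aryl addition), lower pyran last (second Mitsunobu closure).
- Stereochemistry: C4(u) from ligand-controlled CuH conjugate reduction of the indenone; C2(u) from CBS reduction, then SN2 inversion; C2(l) from catalytic asymmetric alkynylation, then SN2 inversion; C3(l) and C4(l) from osmylation of a Z-allylic silyl ether anti to the allylic oxygen.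

Key step: step 8

Conventions: flavonoid numbering; (u) is the upper flavan unit, (l) the lower flavan-3,4-diol unit. The target is (2S,4S)-2,4-trans in the upper unit and (2R,3R,4R)-all-cis in the lower unit.
Assumption: the sense of induction written for the ligand-controlled steps 7 and 16 follows the usual models; if the antipode forms, the mirror-image ligand is used.
Remark: the all-cis 3,4-diol is acid-labile at C4(l), so the lower diol is unveiled only in the last, neutral step.

**Step 1**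
Reactants: 1 2',3'-dihydroxyacetophenone
Product: 2 1-[2,3-bis(benzyloxy)phenyl]ethanone
Conditions: BnBr (2.5 equiv), K2CO3, DMF, 60 °C
Reagents that add atoms: benzyl bromide, BrCc1ccccc1
Why: Williamson etherification of both phenols, the hydrogen-bonded 2'-OH also being alkylated under warm carbonate/DMF conditions.

**Step 2**
Reactants: 2 1-[2,3-bis(benzyloxy)phenyl]ethanone
Product: 3 1-[2,3-bis(benzyloxy)-6-bromophenyl]ethanone
Conditions: NBS (1.05 equiv), MeCN, 0 °C to rt, dark
Reagents that add atoms: N-bromosuccinimide, O=C1CCC(=O)N1Br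
Why: Electrophilic aromatic bromination should go para to the 3'-benzyloxy group, the only ether lying in the ring plane (the 2'-ether is twisted between two ortho neighbours), as is known for 2,3-dialkoxybenzaldehydes, which places the halogen where the five-membered ring will close.

**Step 3**
Reactants: 4 2,3,4-trihydroxybenzaldehyde
Product: 5 2,3-dihydroxy-4-(methoxymethoxy)benzaldehyde
Conditions: MOMCl (1.05 equiv), iPr2NEt (1.1 equiv), DMF, 0 °C
Reagents that add atoms: chloromethyl methyl ether, COCCl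
Why: Selective O-alkylation (MOM ether formation) of the most acidic phenol, the 4-OH para to the formyl group, while the 2-OH is held in a hydrogen bond to the aldehyde.

**Step 4**
Reactants: 5 2,3-dihydroxy-4-(methoxymethoxy)benzaldehyde
Product: 6 2,3-bis(benzyloxy)-4-(methoxymethoxy)benzaldehyde
Conditions: BnBr (2.5 equiv), K2CO3, DMF, 50 °C
Reagents that add atoms: benzyl bromide, BrCc1ccccc1
Why: Williamson etherification of the two remaining phenols leaves the future O1(l) as the only oxygen with an orthogonal (MOM) group.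

**Step 5**
Reactants: 3 1-[2,3-bis(benzyloxy)-6-bromophenyl]ethanone; 6 2,3-bis(benzyloxy)-4-(methoxymethoxy)benzaldehyde
Product: 7 (E)-1-[2,3-bis(benzyloxy)-6-bromophenyl]-3-[2,3-bis(benzyloxy)-4-(methoxymethoxy)phenyl]prop-2-en-1-one
Conditions: KOH (aq.), EtOH/THF, rt
Reagents that add atoms: none
Why: Claisen–Schmidt condensation of the methyl ketone enolate with the non-enolisable aldehyde, dehydration giving the (E)-enone.

**Step 6**
Reactants: 7 (E)-chalcone
Product: 8 6,7-bis(benzyloxy)-3-[2,3-bis(benzyloxy)-4-(methoxymethoxy)phenyl]-1H-inden-1-one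
Conditions: Pd(OAc)2 (5 mol %), PPh3 (10 mol %), K2CO3, DMF, 100 °C
Reagents that add atoms: none
Why: Intramolecular Heck reaction (oxidative addition of zerovalent palladium to C–Br, aryl transfer to the enone β-carbon, β-hydride elimination), which gives 3-arylindenones from 2'-bromochalcones when no hydride donor is present.

**Step 7**
Reactants: 8 3-arylindenone
Product: 10 (3R)-6,7-bis(benzyloxy)-3-[2,3-bis(benzyloxy)-4-(methoxymethoxy)phenyl]-2,3-dihydro-1H-inden-1-one, via silyl enol ether 9 (not isolated)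
Conditions: Cu(OAc)2·H2O (3 mol %), (S)-DTBM-SEGPHOS (3 mol %), (EtO)2MeSiH (1.5 equiv), toluene, 0 °C; then K2CO3, MeOH/H2O
Reagents that add atoms: none
Why: Copper hydride-catalysed asymmetric conjugate reduction (1,4-hydrosilylation) of a β,β-disubstituted cyclic enone, in which the bisphosphine-bound CuH adds hydride to one face of C3 of the flat indenone and so sets C4(u), the ketone staying masked as silyl enol ether 9 until work-up.

**Step 8**
Reactants: 10 (3R)-3-aryl-6,7-bis(benzyloxy)indan-1-one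
Product: 12 (4S)-7,8-bis(benzyloxy)-4-[2,3-bis(benzyloxy)-4-(methoxymethoxy)phenyl]-3,4-dihydro-2H-chromen-2-one, via Criegee peroxyhemiketal 11 (not isolated)
Conditions: mCPBA (1.5 equiv), NaHCO3, CH2Cl2, 0 °C to rt
Reagents that add atoms: 3-chloroperoxybenzoic acid, OOC(=O)c1cccc(Cl)c1
Why: The peracid adds to the C1 carbonyl to give peroxyhemiketal 11, and the aryl carbon C7a, made electron-rich by its ortho benzyloxy group, then shifts from C1 to the proximal peroxide oxygen as 3-chlorobenzoate leaves, which cleaves C1–C7a and forms O1(u)–C8a(u). This is the Baeyer–Villiger oxidation of 1-indanones to 3,4-dihydrocoumarins, a reaction known for 3-arylindanones. The six-membered lactone arises by ring expansion through a 1,2-shift (oxygen insertion into the five-membered ring), not by a cyclisation, so no ring-closure mode has to be met. No stereocentre is formed, and C4(u) is neither the migrating centre nor enolisable, so the configuration from step 7 is carried through unchanged. The step needs aryl rather than methylene migration, which the higher migratory aptitude of an ortho-alkoxyaryl group over a primary alkyl group secures, and oxidation of the ketone rather than of the polyalkoxyarenes, which bicarbonate buffering and low temperature secure.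

**Step 9**
Reactants: 12 dihydrocoumarin
Product: 13 (3R)-3-[3,4-bis(benzyloxy)-2-hydroxyphenyl]-3-[2,3-bis(benzyloxy)-4-(methoxymethoxy)phenyl]-N-methoxy-N-methylpropanamide
Conditions: MeNH(OMe)·HCl (3 equiv), Me3Al (3 equiv), CH2Cl2, 0 °C to rt; then cold 0.5 M HCl
Reagents that add atoms: N,O-dimethylhydroxylamine hydrochloride, CNOC.Cl
Why: Weinreb aminolysis of the aryl ester lactone by the aluminium amide made in the flask opens the ring to the N-methoxy-N-methylamide and frees the C8a(u) phenol.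

**Step 10**
Reactants: 13 Weinreb amide; 14 1-(benzyloxy)-4-bromobenzene
Product: 16 (3R)-3-[3,4-bis(benzyloxy)-2-hydroxyphenyl]-1-[4-(benzyloxy)phenyl]-3-[2,3-bis(benzyloxy)-4-(methoxymethoxy)phenyl]propan-1-one, via 4-(benzyloxy)phenylmagnesium bromide 15 (not isolated)
Conditions: 14, Mg, THF, 40 °C; then 13 (0.3 equiv relative to 15), THF, 0 °C to rt; aq. NH4Cl
Reagents that add atoms: none
Why: Grignard addition to the Weinreb amide, whose magnesium-chelated tetrahedral intermediate stops at the ketone, one equivalent of reagent being spent on the phenol.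

**Step 11**
Reactants: 16 ketone
Product: 17 (1R,3R)-3-[3,4-bis(benzyloxy)-2-hydroxyphenyl]-1-[4-(benzyloxy)phenyl]-3-[2,3-bis(benzyloxy)-4-(methoxymethoxy)phenyl]propan-1-ol
Conditions: (S)-Me-CBS oxazaborolidine (20 mol %), BH3·SMe2 (2.2 equiv), THF, −20 °C; MeOH
Reagents that add atoms: none
Why: Corey–Bakshi–Shibata reduction of an aryl alkyl ketone, the (S)-oxazaborolidine delivering hydride to the face that gives the (R)-carbinol (aryl as the large group), with the extra borane consumed by the phenol.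

**Step 12**
Reactants: 17 (1R,3R)-hydroxy phenol
Product: 18 (2S,4S)-7,8-bis(benzyloxy)-2-[4-(benzyloxy)phenyl]-4-[2,3-bis(benzyloxy)-4-(methoxymethoxy)phenyl]-3,4-dihydro-2H-chromene
Conditions: PPh3, DIAD, THF, 0 °C
Reagents that add atoms: none
Why: Intramolecular Mitsunobu etherification (6-exo-tet), in which the phenoxide displaces the oxyphosphonium group with inversion, turning the (R)-carbinol into (S)-C2(u) trans to the C4(u) aryl group.

**Step 13**
Reactants: 18 upper flavan MOM ether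
Product: 19 2,3-bis(benzyloxy)-4-[(2S,4S)-7,8-bis(benzyloxy)-2-[4-(benzyloxy)phenyl]-3,4-dihydro-2H-chromen-4-yl]phenol
Conditions: HCl (1.25 M in MeOH), THF, 30 °C
Reagents that add atoms: none
Why: Acid-catalysed methanolysis of the aryl MOM acetal, which under these dilute conditions should be far more labile than the benzyl ethers and the flavan ring.

**Step 14**
Reactants: 19 phenol
Product: 20 6-iodo derivative of 19 (iodine at C4a(l), ortho to the free OH)
Conditions: NIS (1.05 equiv), CH2Cl2/MeCN, 0 °C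
Reagents that add atoms: N-iodosuccinimide, O=C1CCC(=O)N1I
Why: Electrophilic aromatic iodination of the free phenol, the most activated ring, at its only open ortho position (the para position carries the upper unit).

**Step 15**
Reactants: 20 iodophenol
Product: 21 tert-butyldimethylsilyl ether of 20
Conditions: TBSCl, imidazole, DMF, 40 °C
Reagents that add atoms: tert-butyldimethylsilyl chloride, CC(C)(C)[Si](C)(C)Cl
Why: Silylation of the phenol prevents benzofuran formation in the coupling and acetal formation through the phenol later.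

**Step 16**
Reactants: 22 4-(benzyloxy)benzaldehyde
Product: 23 (S)-1-[4-(benzyloxy)phenyl]-3-(trimethylsilyl)prop-2-yn-1-ol
Conditions: trimethylsilylacetylene (3 equiv), Me2Zn (3 equiv), (R,R)-ProPhenol (10 mol %), toluene, 0 °C; aq. NH4Cl
Reagents that add atoms: trimethylsilylacetylene, C#C[Si](C)(C)C
Why: Catalytic enantioselective alkynylation of an aromatic aldehyde by a zinc acetylide bound to the dinuclear zinc–ProPhenol catalyst, which sets the carbinol centre that becomes C2(l).

**Step 17**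
Reactants: 23 silylalkynyl carbinol
Product: 24 (R)-1-[4-(benzyloxy)phenyl]prop-2-yn-1-ol
Conditions: K2CO3 (cat.), MeOH, rt
Reagents that add atoms: none
Why: Base-catalysed methanolysis of the alkynyl C–Si bond (protodesilylation) leaves the carbinol centre untouched, the descriptor changing only through the priority rules.

**Step 18**
Reactants: 24 propargylic alcohol
Product: 25 (R)-tert-butyl({1-[4-(benzyloxy)phenyl]prop-2-yn-1-yl}oxy)dimethylsilane
Conditions: TBSCl, imidazole, DMF, rt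
Reagents that add atoms: tert-butyldimethylsilyl chloride, CC(C)(C)[Si](C)(C)Cl
Why: Silylation gives the silyl ether that later directs the osmylation and keeps this oxygen distinct from the diol.

**Step 19**
Reactants: 21 aryl iodide; 25 terminal alkyne
Product: 26 21 with iodine replaced by the (3S)-3-[4-(benzyloxy)phenyl]-3-(tert-butyldimethylsilyloxy)prop-1-yn-1-yl group
Conditions: PdCl2(PPh3)2 (5 mol %), CuI (10 mol %), Et3N/THF, 40 °C
Reagents that add atoms: none
Why: Sonogashira coupling of the aryl iodide with the terminal alkyne forms the C4(l)–C4a(l) bond without touching the propargylic centre.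

**Step 20**
Reactants: 26 diaryl alkyne
Product: 27 (Z)-alkene: 21 with iodine replaced by the (1Z,3R)-3-[4-(benzyloxy)phenyl]-3-(tert-butyldimethylsilyloxy)prop-1-en-1-yl group
Conditions: H2 (1 atm), Pd/CaCO3 poisoned with Pb(OAc)2 (Lindlar catalyst), quinoline, EtOAc, rt
Reagents that add atoms: none
Why: Lindlar semi-hydrogenation adds hydrogen syn to the alkyne and stops at the (Z)-alkene, leaving benzyl ethers intact.

**Step 21**
Reactants: 27 (Z)-allylic silyl ether
Product: 28 diol: 21 with iodine replaced by the (1R,2R,3S)-3-[4-(benzyloxy)phenyl]-3-(tert-butyldimethylsilyloxy)-1,2-dihydroxypropyl group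
Conditions: OsO4 (5 mol %), NMO (2 equiv), acetone/H2O, rt
Reagents that add atoms: N-methylmorpholine N-oxide, C[N+]1([O-])CCOCC1; water, O (both oxygens pass through catalytic OsO4, O=[Os](=O)(=O)=O)
Why: Catalytic syn-dihydroxylation in which, with the allylic C–H eclipsing the Z double bond (allylic 1,3-strain), OsO4 should add anti to the allylic silyloxy group (the empirical rule for allylic ethers), so C3(l)–OH is erythro to C2(l)–O and syn addition to the Z-alkene makes C3(l)/C4(l) erythro.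

**Step 22**
Reactants: 28 diol
Product: 29 1,2-O-benzylidene acetal of 28 (cis-4,5-disubstituted 2-phenyl-1,3-dioxolane, both epimers at the acetal carbon)
Conditions: PhCH(OMe)2, PPTS (cat.), CH2Cl2, rt
Reagents that add atoms: benzaldehyde dimethyl acetal, COC(OC)c1ccccc1
Why: Acid-catalysed transacetalisation ties the erythro diol into a cis-dioxolane, a protecting group that falls in the final hydrogenolysis.

**Step 23**
Reactants: 29 bis-silyl ether
Product: 30 29 with both silyl groups removed (free C8a(l) phenol, free (S)-C2(l) carbinol)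
Conditions: TBAF (2.5 equiv), THF, 0 °C; aq. NH4Cl
Reagents that add atoms: none
Why: Fluoride-mediated desilylation frees the phenol and the C2(l) carbinol in one operation, the acetal being stable to base.

**Step 24**
Reactants: 30 hydroxy phenol
Product: 31 hexa-O-benzyl-3,4-O-benzylidene derivative of the target
Conditions: PPh3, DIAD, toluene, 0 °C
Reagents that add atoms: none
Why: Intramolecular Mitsunobu etherification (6-exo-tet) closes the lower pyran with SN2 inversion at C2(l), which places the aryl group cis to the C3(l) and C4(l) oxygens.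

**Step 25**
Reactants: 31 protected dimer
Product: 32 CNP0209379.1
Conditions: H2 (1 atm), Pd(OH)2/C, THF/MeOH, rt
Reagents that add atoms: none
Why: Hydrogenolysis of the six benzyl ethers and the benzylidene acetal under neutral conditions, which avoid acid-induced epimerisation at C4(l) and C2(u).

**Compound list**
1 | 2',3'-dihydroxyacetophenone | CC(=O)c1cccc(O)c1O | starting material
2 | 1-[2,3-bis(benzyloxy)phenyl]ethanone | CC(=O)c1cccc(OCc2ccccc2)c1OCc3ccccc3 | intermediate
3 | 1-[2,3-bis(benzyloxy)-6-bromophenyl]ethanone | CC(=O)c1c(Br)ccc(OCc2ccccc2)c1OCc3ccccc3 | intermediate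
4 | 2,3,4-trihydroxybenzaldehyde | O=Cc1ccc(O)c(O)c1O | starting material
5 | 2,3-dihydroxy-4-(methoxymethoxy)benzaldehyde | COCOc1ccc(C=O)c(O)c1O | intermediate
6 | 2,3-bis(benzyloxy)-4-(methoxymethoxy)benzaldehyde | COCOc1ccc(C=O)c(OCc2ccccc2)c1OCc3ccccc3 | intermediate
7 | (E)-1-[2,3-bis(benzyloxy)-6-bromophenyl]-3-[2,3-bis(benzyloxy)-4-(methoxymethoxy)phenyl]prop-2-en-1-one | O=C(/C=C/c1ccc(OCOC)c(OCc2ccccc2)c1OCc3ccccc3)c4c(Br)ccc(OCc5ccccc5)c4OCc6ccccc6 | intermediate
8 | 6,7-bis(benzyloxy)-3-[2,3-bis(benzyloxy)-4-(methoxymethoxy)phenyl]-1H-inden-1-one | O=C1C=C(c2ccc(OCOC)c(OCc3ccccc3)c2OCc4ccccc4)c5ccc(OCc6ccccc6)c(OCc7ccccc7)c15 | intermediate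
9 | diethoxy(methyl)silyl enol ether of 10 (C1–O–Si, C1=C2; aryl-bearing carbon R) | CCO[Si](C)(OCC)OC1=C[C@@H](c2ccc(OCOC)c(OCc3ccccc3)c2OCc4ccccc4)c5ccc(OCc6ccccc6)c(OCc7ccccc7)c15 | intermediate
10 | (3R)-6,7-bis(benzyloxy)-3-[2,3-bis(benzyloxy)-4-(methoxymethoxy)phenyl]-2,3-dihydro-1H-inden-1-one | O=C1C[C@@H](c2ccc(OCOC)c(OCc3ccccc3)c2OCc4ccccc4)c5ccc(OCc6ccccc6)c(OCc7ccccc7)c15 | intermediate
11 | Criegee adduct of 10: 1-hydroxy-1-(3-chlorobenzoylperoxy)indane, both C1 epimers | OC1(OOC(=O)c2cccc(Cl)c2)C[C@@H](c3ccc(OCOC)c(OCc4ccccc4)c3OCc5ccccc5)c6ccc(OCc7ccccc7)c(OCc8ccccc8)c16 | intermediate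
12 | (4S)-7,8-bis(benzyloxy)-4-[2,3-bis(benzyloxy)-4-(methoxymethoxy)phenyl]-3,4-dihydro-2H-chromen-2-one | O=C1C[C@@H](c2ccc(OCOC)c(OCc3ccccc3)c2OCc4ccccc4)c5ccc(OCc6ccccc6)c(OCc7ccccc7)c5O1 | intermediate
13 | (3R)-3-[3,4-bis(benzyloxy)-2-hydroxyphenyl]-3-[2,3-bis(benzyloxy)-4-(methoxymethoxy)phenyl]-N-methoxy-N-methylpropanamide | CON(C)C(=O)C[C@@H](c1ccc(OCOC)c(OCc2ccccc2)c1OCc3ccccc3)c4ccc(OCc5ccccc5)c(OCc6ccccc6)c4O | intermediate
14 | 1-(benzyloxy)-4-bromobenzene | Brc1ccc(OCc2ccccc2)cc1 | starting material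
15 | 4-(benzyloxy)phenylmagnesium bromide | Br[Mg]c1ccc(OCc2ccccc2)cc1 | intermediate
16 | (3R)-3-[3,4-bis(benzyloxy)-2-hydroxyphenyl]-1-[4-(benzyloxy)phenyl]-3-[2,3-bis(benzyloxy)-4-(methoxymethoxy)phenyl]propan-1-one | O=C(C[C@@H](c1ccc(OCOC)c(OCc2ccccc2)c1OCc3ccccc3)c4ccc(OCc5ccccc5)c(OCc6ccccc6)c4O)c7ccc(OCc8ccccc8)cc7 | intermediate
17 | (1R,3R)-3-[3,4-bis(benzyloxy)-2-hydroxyphenyl]-1-[4-(benzyloxy)phenyl]-3-[2,3-bis(benzyloxy)-4-(methoxymethoxy)phenyl]propan-1-ol | O[C@H](C[C@@H](c1ccc(OCOC)c(OCc2ccccc2)c1OCc3ccccc3)c4ccc(OCc5ccccc5)c(OCc6ccccc6)c4O)c7ccc(OCc8ccccc8)cc7 | intermediate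
18 | (2S,4S)-7,8-bis(benzyloxy)-2-[4-(benzyloxy)phenyl]-4-[2,3-bis(benzyloxy)-4-(methoxymethoxy)phenyl]-3,4-dihydro-2H-chromene (2,4-trans) | C(Oc1ccc([C@@H]2C[C@@H](c3ccc(OCOC)c(OCc4ccccc4)c3OCc5ccccc5)c6ccc(OCc7ccccc7)c(OCc8ccccc8)c6O2)cc1)c9ccccc9 | intermediate
19 | 2,3-bis(benzyloxy)-4-[(2S,4S)-7,8-bis(benzyloxy)-2-[4-(benzyloxy)phenyl]-3,4-dihydro-2H-chromen-4-yl]phenol | C(Oc1ccc([C@@H]2C[C@@H](c3ccc(O)c(OCc4ccccc4)c3OCc5ccccc5)c6ccc(OCc7ccccc7)c(OCc8ccccc8)c6O2)cc1)c9ccccc9 | intermediate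
20 | 6-iodo derivative of 19 (iodine at C4a(l); upper unit unchanged) | C(Oc1ccc([C@@H]2C[C@@H](c3cc(I)c(O)c(OCc4ccccc4)c3OCc5ccccc5)c6ccc(OCc7ccccc7)c(OCc8ccccc8)c6O2)cc1)c9ccccc9 | intermediate
21 | tert-butyldimethylsilyl ether of phenol 20 | C(Oc1ccc([C@@H]2C[C@@H](c3cc(I)c(O[Si](C)(C)C(C)(C)C)c(OCc4ccccc4)c3OCc5ccccc5)c6ccc(OCc7ccccc7)c(OCc8ccccc8)c6O2)cc1)c9ccccc9 | intermediate
22 | 4-(benzyloxy)benzaldehyde | O=Cc1ccc(OCc2ccccc2)cc1 | starting material
23 | (S)-1-[4-(benzyloxy)phenyl]-3-(trimethylsilyl)prop-2-yn-1-ol | C[Si](C)(C)C#C[C@@H](O)c1ccc(OCc2ccccc2)cc1 | intermediate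
24 | (R)-1-[4-(benzyloxy)phenyl]prop-2-yn-1-ol | C#C[C@@H](O)c1ccc(OCc2ccccc2)cc1 | intermediate
25 | (R)-tert-butyl({1-[4-(benzyloxy)phenyl]prop-2-yn-1-yl}oxy)dimethylsilane | C#C[C@@H](O[Si](C)(C)C(C)(C)C)c1ccc(OCc2ccccc2)cc1 | intermediate
26 | 21 with iodine replaced by the (3S)-3-[4-(benzyloxy)phenyl]-3-(tert-butyldimethylsilyloxy)prop-1-yn-1-yl group | C(Oc1ccc([C@@H]2C[C@@H](c3cc(C#C[C@@H](O[Si](C)(C)C(C)(C)C)c%10ccc(OCc%11ccccc%11)cc%10)c(O[Si](C)(C)C(C)(C)C)c(OCc4ccccc4)c3OCc5ccccc5)c6ccc(OCc7ccccc7)c(OCc8ccccc8)c6O2)cc1)c9ccccc9 | intermediate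
27 | 21 with iodine replaced by the (1Z,3R)-3-[4-(benzyloxy)phenyl]-3-(tert-butyldimethylsilyloxy)prop-1-en-1-yl group | C(Oc1ccc([C@@H]2C[C@@H](c3cc(/C=C\[C@@H](O[Si](C)(C)C(C)(C)C)c%10ccc(OCc%11ccccc%11)cc%10)c(O[Si](C)(C)C(C)(C)C)c(OCc4ccccc4)c3OCc5ccccc5)c6ccc(OCc7ccccc7)c(OCc8ccccc8)c6O2)cc1)c9ccccc9 | intermediate
28 | 21 with iodine replaced by the (1R,2R,3S)-3-[4-(benzyloxy)phenyl]-3-(tert-butyldimethylsilyloxy)-1,2-dihydroxypropyl group (all erythro) | C(Oc1ccc([C@@H]2C[C@@H](c3cc([C@@H](O)[C@@H](O)[C@@H](O[Si](C)(C)C(C)(C)C)c%10ccc(OCc%11ccccc%11)cc%10)c(O[Si](C)(C)C(C)(C)C)c(OCc4ccccc4)c3OCc5ccccc5)c6ccc(OCc7ccccc7)c(OCc8ccccc8)c6O2)cc1)c9ccccc9 | intermediate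
29 | 1,2-O-benzylidene acetal of diol 28 (cis-dioxolane, acetal carbon as both epimers) | C(Oc1ccc([C@@H]2C[C@@H](c3cc([C@H]%12OC(c%13ccccc%13)O[C@H]%12[C@@H](O[Si](C)(C)C(C)(C)C)c%10ccc(OCc%11ccccc%11)cc%10)c(O[Si](C)(C)C(C)(C)C)c(OCc4ccccc4)c3OCc5ccccc5)c6ccc(OCc7ccccc7)c(OCc8ccccc8)c6O2)cc1)c9ccccc9 | intermediate
30 | 29 with both silyl groups removed (free C8a(l) phenol, free (S)-C2(l) carbinol) | C(Oc1ccc([C@@H]2C[C@@H](c3cc([C@H]%12OC(c%13ccccc%13)O[C@H]%12[C@@H](O)c%10ccc(OCc%11ccccc%11)cc%10)c(O)c(OCc4ccccc4)c3OCc5ccccc5)c6ccc(OCc7ccccc7)c(OCc8ccccc8)c6O2)cc1)c9ccccc9 | intermediate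
31 | hexa-O-benzyl-3,4-O-benzylidene derivative of the target (upper unit (2S), 2,4-trans; lower unit (2R), all-cis, cis-fused dioxolane at C3(l)/C4(l)) | C(Oc1ccc([C@@H]2C[C@@H](c3cc4c(c(OCc5ccccc5)c3OCc5ccccc5)O[C@H](c3ccc(OCc5ccccc5)cc3)[C@@H]5OC(c6ccccc6)O[C@H]45)c3ccc(OCc4ccccc4)c(OCc4ccccc4)c3O2)cc1)c1ccccc1 | intermediate
32 | CNP0209379.1: (2S,4S)-7,8-dihydroxy-2-(4-hydroxyphenyl)chroman-4-yl unit bonded through C4(u) to C6(l) of (2R,3R,4R)-2-(4-hydroxyphenyl)chromane-3,4,7,8-tetrol | Oc1ccc([C@@H]2C[C@@H](c3cc4c(c(O)c3O)O[C@H](c3ccc(O)cc3)[C@H](O)[C@@H]4O)c3ccc(O)c(O)c3O2)cc1 | target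

**Step count**
Total steps: 25. Longest linear sequence: 20 steps (1, 2, 5–15, 19–25); steps 3–4 and 16–18 are side branches.

**Steps most likely to fail**

Step 21. The osmylation may show poor facial selectivity, because the aryl group on the allylic stereocentre competes with the silyloxy group, and the hindered Z-alkene may react slowly. Fallback: catalyst control instead of substrate control, setting out from 21. A Heck coupling of 21 with 1-[4-(benzyloxy)phenyl]prop-2-en-1-one (Pd(OAc)2, Et3N, DMF) gives the (E)-enone F1. Nucleophilic asymmetric epoxidation (La(OiPr)3, (S)-BINOL, Ph3As=O, TBHP, THF) gives the (2R,3S)-trans-epoxy ketone F2. Chelation-controlled reduction with Zn(BH4)2 gives the anti-epoxy alcohol F3. BF3·OEt2-mediated insertion of benzaldehyde, with inversion at the benzylic epoxide carbon, gives the cis-dioxolane alcohol F4. TBAF then removes the aryl silyl ether and the route is rejoined at 30.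

Step 24. The electron-rich benzylic oxyphosphonium intermediate may ionise, which would lose the inversion at C2(l), or it may eliminate. Fallback, setting out from 30: oxidation of the benzylic carbinol with MnO2 gives a ketone that closes onto the phenol as the cyclic hemiketal F5. Ionic reduction (Et3SiH, BF3·OEt2, CH2Cl2, −78 °C) of the derived oxocarbenium ion adds hydride anti to the cis-fused dioxolane and returns to 31 with the 2,3-cis arrangement, without any SN2 step.

Step 7. The copper hydride may reduce the aryl ketone in a 1,2-sense, or discriminate poorly between the faces of the hindered β-carbon. Fallback, setting out from 8: CBS 1,2-reduction with the oxazaborolidine enantiomer that gives the (1S)-carbinol ((R)-Me-CBS on the usual model) gives the indenol F6. A DABCO-mediated suprafacial 1,3-hydrogen shift (THF, 60 °C) then transfers the chirality from C1 to C3 and tautomerises to 10.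

**Further compounds**
F1 | step 21 | (E)-enone: 21 with iodine replaced by the (E)-3-[4-(benzyloxy)phenyl]-3-oxoprop-1-en-1-yl group | C(Oc1ccc([C@@H]2C[C@@H](c3cc(/C=C/C(=O)c%10ccc(OCc%11ccccc%11)cc%10)c(O[Si](C)(C)C(C)(C)C)c(OCc4ccccc4)c3OCc5ccccc5)c6ccc(OCc7ccccc7)c(OCc8ccccc8)c6O2)cc1)c9ccccc9
F2 | step 21 | (2R,3S)-trans-epoxy ketone of F1 | C(Oc1ccc([C@@H]2C[C@@H](c3cc([C@@H]%12O[C@H]%12C(=O)c%10ccc(OCc%11ccccc%11)cc%10)c(O[Si](C)(C)C(C)(C)C)c(OCc4ccccc4)c3OCc5ccccc5)c6ccc(OCc7ccccc7)c(OCc8ccccc8)c6O2)cc1)c9ccccc9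
F3 | step 21 | anti-epoxy alcohol from F2 ((S)-carbinol at C2(l)) | C(Oc1ccc([C@@H]2C[C@@H](c3cc([C@@H]%12O[C@H]%12[C@@H](O)c%10ccc(OCc%11ccccc%11)cc%10)c(O[Si](C)(C)C(C)(C)C)c(OCc4ccccc4)c3OCc5ccccc5)c6ccc(OCc7ccccc7)c(OCc8ccccc8)c6O2)cc1)c9ccccc9
F4 | step 21 | cis-dioxolane alcohol: 29 with free C2(l)–OH and the aryl silyl ether kept | C(Oc1ccc([C@@H]2C[C@@H](c3cc([C@H]%12OC(c%13ccccc%13)O[C@H]%12[C@@H](O)c%10ccc(OCc%11ccccc%11)cc%10)c(O[Si](C)(C)C(C)(C)C)c(OCc4ccccc4)c3OCc5ccccc5)c6ccc(OCc7ccccc7)c(OCc8ccccc8)c6O2)cc1)c9ccccc9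
F5 | step 24 | cyclic hemiketal: 31 bearing OH at C2(l) (anomeric mixture, in equilibrium with the open C2(l) ketone) | C(Oc1ccc([C@@H]2C[C@@H](c3cc4c(c(OCc5ccccc5)c3OCc5ccccc5)OC(O)(c3ccc(OCc5ccccc5)cc3)[C@@H]5OC(c6ccccc6)O[C@H]45)c3ccc(OCc4ccccc4)c(OCc4ccccc4)c3O2)cc1)c1ccccc1
F6 | step 7 | (1S)-6,7-bis(benzyloxy)-3-[2,3-bis(benzyloxy)-4-(methoxymethoxy)phenyl]-1H-inden-1-ol | O[C@H]1C=C(c2ccc(OCOC)c(OCc3ccccc3)c2OCc4ccccc4)c5ccc(OCc6ccccc6)c(OCc7ccccc7)c15
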